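A direct plan would follow the likely biogenesis, a phenol oxidative coupling of two bibenzyl halves made by Wittig olefination and alkene reduction. The halves would be 2,6-dibromo-4-[2-(3-methoxyphenyl)ethyl]phenol A1 and 4-[2-(3-benzyloxyphenyl)ethyl]-2,6-dichlorophenol A2. Anodic cross-coupling would give the 6-aryloxy-6-bromodienone A3, zinc would reduce it to the halogenated diaryl ether A4, and hydrogenolysis would remove three halogens and the benzyl group.
- The anodic cross-coupling of A1 with A2 would be the weakest step: an intermolecular, cross-selective C–O coupling of two nearly equal phenols has no precedent, and homo-coupling or over-oxidation would be expected.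
- The halogen blocking groups would be the second weakness: four halogens would be carried only to be removed, and they would force MOM protection and diimide in place of hydrogen in both halves, so most steps would build nothing.
- The final hydrogenolysis would be the third: four cleavages in one operation on the finished skeleton would risk partly halogenated material that is hard to separate.

**Retrosynthetic overview**
Ring letters: A = 3-hydroxyphenyl, C = the para-phenylene ring on the ether oxygen, B = the central phenol ring (C1 OH, C2 O-aryl, C4 arylethyl chain), D = 3-methoxyphenyl.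
Ring B would not be bought as an arene but built last from open-chain carbons by a Robinson annulation that forms C4–C5 and C2=C3. The partners are 4-(3-methoxyphenyl)butanal (ring D, one bridge, C3 and C4) and an aryloxymethyl vinyl ketone (rings A and C, the ether oxygen, C1, C2, C5, C6); dehydrogenation then aromatises the cyclohexenone.
The ether bond O–C2 of ring B would thus be made early as a Williamson ether at a CH2 group, with no aryl C–O coupling; rings A, C and D come from commercial arenes.
The 1,2,4-pattern of ring B follows from the connectivity of the annulation, so no halogen blocking groups, no oxidative phenol coupling and no multiple dehalogenation are needed; one benzyl ether is removed at the end.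

Key step: step 6

Remark: the target is achiral; the only stereocentre on the way (C4 of 12) forms as a racemate and is removed by aromatisation. Compounds 1, 2, 8 and the reagents named are taken as commercial.

Step 1
Reactants: 1 4-acetoxystyrene (4-vinylphenyl acetate); 2 1-(benzyloxy)-3-bromobenzene
Product: 5 4-[2-(3-benzyloxyphenyl)ethyl]phenol, via alkyl-9-BBN borane 3 (not isolated), via bibenzyl aryl acetate 4 (not isolated)
Conditions: 9-BBN, THF, 0 °C → rt; then 2, PdCl2(dppf) (3 mol%; dppf = 1,1'-bis(diphenylphosphino)ferrocene), aq. K3PO4, DMF, 60 °C; then NaOH, MeOH, rt; HCl work-up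
Reagents that add atoms: none
Why: B-alkyl Suzuki–Miyaura coupling, in which anti-Markovnikov hydroboration of the styrene and coupling of the primary alkylborane with the aryl bromide make the bibenzyl directly at the saturated level, so the benzyl ether never meets hydrogen, and hydroxide then cleaves the aryl acetate in the same flask.

Step 2
Reactants: 5 4-[2-(3-benzyloxyphenyl)ethyl]phenol
Product: 6 2-{4-[2-(3-benzyloxyphenyl)ethyl]phenoxy}-N-methoxy-N-methylacetamide
Conditions: ClCH2C(O)N(OMe)Me, K2CO3, NaI (cat.), acetone, reflux
Reagents that add atoms: 2-chloro-N-methoxy-N-methylacetamide, CON(C)C(=O)CCl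
Why: Williamson ether synthesis, an SN2 displacement by the only free phenoxide on an activated α-halo amide, which makes the future diaryl ether bond of ring B at an sp3 carbon.

Step 3
Reactants: 6 2-{4-[2-(3-benzyloxyphenyl)ethyl]phenoxy}-N-methoxy-N-methylacetamide
Product: 7 1-{4-[2-(3-benzyloxyphenyl)ethyl]phenoxy}but-3-en-2-one
Conditions: CH2=CHMgBr, THF, −20 → 0 °C; inverse quench into cold 1 M HCl; kept cold with a trace of BHT and used at once
Reagents that add atoms: vinylmagnesium bromide, C=C[Mg]Br
Why: Weinreb ketone synthesis, in which the magnesium chelate of the tetrahedral adduct prevents a second addition and the acidic inverse quench protonates the liberated N,O-dimethylhydroxylamine so that it cannot add to the enone.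

Step 4
Reactants: 8 4-(3-methoxyphenyl)butanoic acid
Product: 9 4-(3-methoxyphenyl)butan-1-ol
Conditions: BH3·SMe2, THF, 0 °C → rt; MeOH quench, aqueous work-up
Reagents that add atoms: none
Why: Borane reduction of a carboxylic acid through its acyloxyborane is fast and chemoselective, and the anisole ring is inert.

Step 5
Reactants: 9 4-(3-methoxyphenyl)butan-1-ol
Product: 10 4-(3-methoxyphenyl)butanal
Conditions: TEMPO (10 mol%), PhI(OAc)2, CH2Cl2, rt
Reagents that add atoms: none
Why: Oxoammonium (TEMPO) oxidation of a primary alcohol stops at the aldehyde under anhydrous conditions and gives an aldehyde clean enough to be used fresh in the annulation.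

Step 6
Reactants: 7 1-{4-[2-(3-benzyloxyphenyl)ethyl]phenoxy}but-3-en-2-one; 10 4-(3-methoxyphenyl)butanal
Product: 12 2-{4-[2-(3-benzyloxyphenyl)ethyl]phenoxy}-4-[2-(3-methoxyphenyl)ethyl]cyclohex-2-en-1-one (racemic), via 2,6-disubstituted 5-oxohexanal 11 (not isolated)
Conditions: 10 (1.2 equiv), Et2NH (0.3 equiv), MeCN, 0 °C → rt, 7 added slowly; then aq. KOH, Bu4NOH (cat.), THF, 45 °C
Reagents that add atoms: none
Why: Robinson annulation run as two stages in one flask: the enamine formed from aldehyde 10 and Et2NH adds through its α-carbon to the terminal carbon of vinyl ketone 7 (Michael addition, bond C4–C5 of ring B) to give ketoaldehyde 11, and hydroxide then enolises the ketone towards the aryloxy-bearing CH2, which attacks the aldehyde and loses water (aldol condensation, bond C2=C3). The closest known reaction type is the amine-catalysed annulation of α-monosubstituted aldehydes with methyl vinyl ketone to 4-substituted cyclohex-2-enones, together with the use of alkoxymethyl vinyl ketones in Robinson annulations to give 2-alkoxy enones. Ring B closes by a 6-(enolendo)-exo-trig aldol addition, the only closure open to 11, since attack from the chain CH2 or from the aldehyde α-carbon would give four-membered rings. The stereocentre C4 forms as a racemate without control, which is harmless because step 7 makes it planar. The step needs a single Michael addition and no self-aldol of 10: the α-branched product aldehyde forms its enamine far more slowly than 10, a small excess of 10 is used and the reactive vinyl ketone is added slowly. The 1,2,4-pattern cannot come out wrong, because by connectivity alone the aldehyde α-carbon ends para and the aryloxy carbon ortho to the carbonyl carbon.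

Step 7
Reactants: 12 2-{4-[2-(3-benzyloxyphenyl)ethyl]phenoxy}-4-[2-(3-methoxyphenyl)ethyl]cyclohex-2-en-1-one (racemic)
Product: 14 2-{4-[2-(3-benzyloxyphenyl)ethyl]phenoxy}-4-[2-(3-methoxyphenyl)ethyl]phenol, via cyclohexa-2,5-dienone 13 (not isolated)
Conditions: Pd(OCOCF3)2 (5 mol%), 2-(dimethylamino)pyridine (10 mol%), TsOH (20 mol%), O2 (1 atm), DMSO, 80 °C
Reagents that add atoms: none
Why: Palladium-catalysed aerobic dehydrogenation of a cyclohexenone, in which a divalent palladium enolate at C6 undergoes β-hydride elimination to the 2,5-dienone, whose C4–H tautomerises irreversibly to the phenol, while oxygen reoxidises zerovalent palladium and the ethers and bibenzyl CH2 groups are not touched.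

Step 8
Reactants: 14 2-{4-[2-(3-benzyloxyphenyl)ethyl]phenoxy}-4-[2-(3-methoxyphenyl)ethyl]phenol
Product: 15 2-{4-[2-(3-hydroxyphenyl)ethyl]phenoxy}-4-[2-(3-methoxyphenyl)ethyl]phenol (target CNP0225725.0)
Conditions: H2 (1 atm), 10% Pd/C, EtOAc–MeOH, rt
Reagents that add atoms: none
Why: Catalytic hydrogenolysis cleaves the single O-benzyl bond, and the methyl ether, the diaryl ether, the phenol and the saturated bridges are inert, so this last step has one job only.

**Compound list**
1 | 4-acetoxystyrene (4-vinylphenyl acetate) | CC(=O)Oc1ccc(C=C)cc1 | starting material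
2 | 1-(benzyloxy)-3-bromobenzene | Brc1cccc(OCc2ccccc2)c1 | starting material
3 | 9-[2-(4-acetoxyphenyl)ethyl]-9-borabicyclo[3.3.1]nonane (not isolated) | CC(=O)Oc1ccc(CCB2C3CCCC2CCC3)cc1 | intermediate
4 | 4-[2-(3-benzyloxyphenyl)ethyl]phenyl acetate (not isolated) | CC(=O)Oc1ccc(CCc2cccc(OCc3ccccc3)c2)cc1 | intermediate
5 | 4-[2-(3-benzyloxyphenyl)ethyl]phenol | Oc1ccc(CCc2cccc(OCc3ccccc3)c2)cc1 | intermediate
6 | 2-{4-[2-(3-benzyloxyphenyl)ethyl]phenoxy}-N-methoxy-N-methylacetamide | CON(C)C(=O)COc1ccc(CCc2cccc(OCc3ccccc3)c2)cc1 | intermediate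
7 | 1-{4-[2-(3-benzyloxyphenyl)ethyl]phenoxy}but-3-en-2-one | C=CC(=O)COc1ccc(CCc2cccc(OCc3ccccc3)c2)cc1 | intermediate
8 | 4-(3-methoxyphenyl)butanoic acid | COc1cccc(CCCC(=O)O)c1 | starting material
9 | 4-(3-methoxyphenyl)butan-1-ol | COc1cccc(CCCCO)c1 | intermediate
10 | 4-(3-methoxyphenyl)butanal | COc1cccc(CCCC=O)c1 | intermediate
11 | 6-{4-[2-(3-benzyloxyphenyl)ethyl]phenoxy}-2-[2-(3-methoxyphenyl)ethyl]-5-oxohexanal, racemic (not isolated) | COc1cccc(CCC(C=O)CCC(=O)COc2ccc(CCc3cccc(OCc4ccccc4)c3)cc2)c1 | intermediate
12 | 2-{4-[2-(3-benzyloxyphenyl)ethyl]phenoxy}-4-[2-(3-methoxyphenyl)ethyl]cyclohex-2-en-1-one, racemic | COc1cccc(CCC2CCC(=O)C(Oc3ccc(CCc4cccc(OCc5ccccc5)c4)cc3)=C2)c1 | intermediate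
13 | 2-{4-[2-(3-benzyloxyphenyl)ethyl]phenoxy}-4-[2-(3-methoxyphenyl)ethyl]cyclohexa-2,5-dien-1-one (not isolated) | COc1cccc(CCC2C=CC(=O)C(Oc3ccc(CCc4cccc(OCc5ccccc5)c4)cc3)=C2)c1 | intermediate
14 | 2-{4-[2-(3-benzyloxyphenyl)ethyl]phenoxy}-4-[2-(3-methoxyphenyl)ethyl]phenol | COc1cccc(CCc2ccc(O)c(Oc3ccc(CCc4cccc(OCc5ccccc5)c4)cc3)c2)c1 | intermediate
15 | 2-{4-[2-(3-hydroxyphenyl)ethyl]phenoxy}-4-[2-(3-methoxyphenyl)ethyl]phenol (achiral) | COc1cccc(CCc2ccc(O)c(Oc3ccc(CCc4cccc(O)c4)cc3)c2)c1 | target

Total step count: 8. Longest linear sequence: 6 (steps 1, 2, 3, 6, 7, 8).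

**Steps most likely to fail**

Step 6 (annulation). The electron-poor vinyl ketone 7 may polymerise or be held as its amine adduct faster than the enamine adds, or 11 may take up a second molecule of 7. The fallback would run the annulation with methyl vinyl ketone, for which it is standard, and bring in the aryloxy group afterwards. Aldehyde 10 and methyl vinyl ketone (Et2NH cat.; then aq. KOH) would give 4-[2-(3-methoxyphenyl)ethyl]cyclohex-2-en-1-one F1. Nucleophilic epoxidation (H2O2, NaOH, MeOH, 0 °C) would give the epoxy ketone 5-[2-(3-methoxyphenyl)ethyl]-7-oxabicyclo[4.1.0]heptan-2-one F2. The potassium salt of phenol 5 (KH, THF–DMPU, 60 °C) would open F2 at the carbon next to the carbonyl group, and loss of water from the β-hydroxy ketone would give the 2-aryloxy enone. This fallback sets out from 10 and 5 and returns to the route at 12.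

Step 7 (aerobic dehydrogenation). The catalyst may fall out as palladium black before conversion is complete, or the electron-rich phenol may be oxidised further. The fallback would be a stoichiometric enolate route. Kinetic deprotonation of 12 at C6 (LiN(iPr)2, THF, −78 °C) and silylation (Me3SiCl) would give the cross-conjugated silyl dienol ether [(6-{4-[2-(3-benzyloxyphenyl)ethyl]phenoxy}-4-[2-(3-methoxyphenyl)ethyl]cyclohexa-1,5-dien-1-yl)oxy]trimethylsilane F3. Saegusa–Ito oxidation (Pd(OAc)2, MeCN, rt) would give dienone 13, which tautomerises to the phenol. This fallback sets out from 12 and returns to the route at 14.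

Step 3 (vinyl ketone from the Weinreb amide). Liberated N,O-dimethylhydroxylamine or a second equivalent of the Grignard reagent may add to the enone during the quench, and the product may polymerise on concentration. The fallback would avoid the organometallic step. Phenoxide from 5 (K2CO3, DMF, 80 °C) would open 2-vinyloxirane at its CH2 terminus to give the allylic alcohol 1-{4-[2-(3-benzyloxyphenyl)ethyl]phenoxy}but-3-en-2-ol F4. Oxidation (Dess–Martin periodinane, NaHCO3, CH2Cl2, 0 °C) just before use would give the vinyl ketone. This fallback sets out from 5 and returns to the route at 7.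

**Further compounds**
F1 | step 6 | 4-[2-(3-methoxyphenyl)ethyl]cyclohex-2-en-1-one, racemic | COc1cccc(CCC2CCC(=O)C=C2)c1
F2 | step 6 | 5-[2-(3-methoxyphenyl)ethyl]-7-oxabicyclo[4.1.0]heptan-2-one, racemic, mixture of diastereomers | COc1cccc(CCC2CCC(=O)C3OC23)c1
F3 | step 7 | [(6-{4-[2-(3-benzyloxyphenyl)ethyl]phenoxy}-4-[2-(3-methoxyphenyl)ethyl]cyclohexa-1,5-dien-1-yl)oxy]trimethylsilane, racemic | COc1cccc(CCC2CC=C(O[Si](C)(C)C)C(Oc3ccc(CCc4cccc(OCc5ccccc5)c4)cc3)=C2)c1
F4 | step 3 | 1-{4-[2-(3-benzyloxyphenyl)ethyl]phenoxy}but-3-en-2-ol, racemic | C=CC(O)COc1ccc(CCc2cccc(OCc3ccccc3)c2)cc1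
A1 | direct plan | 2,6-dibromo-4-[2-(3-methoxyphenyl)ethyl]phenol | COc1cccc(CCc2cc(Br)c(O)c(Br)c2)c1
A2 | direct plan | 4-[2-(3-benzyloxyphenyl)ethyl]-2,6-dichlorophenol | Oc1c(Cl)cc(CCc2cccc(OCc3ccccc3)c2)cc1Cl
A3 | direct plan | 2,6-dibromo-6-{4-[2-(3-benzyloxyphenyl)ethyl]-2,6-dichlorophenoxy}-4-[2-(3-methoxyphenyl)ethyl]cyclohexa-2,4-dien-1-one, racemic | O=C1C(Br)=CC(CCc2cccc(OC)c2)=CC1(Br)Oc1c(Cl)cc(CCc2cccc(OCc3ccccc3)c2)cc1Cl
A4 | direct plan | 2-{4-[2-(3-benzyloxyphenyl)ethyl]-2,6-dichlorophenoxy}-6-bromo-4-[2-(3-methoxyphenyl)ethyl]phenol | COc1cccc(CCc2cc(Br)c(O)c(Oc3c(Cl)cc(CCc4cccc(OCc5ccccc5)c4)cc3Cl)c2)c1
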